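    substrate ⇌ target (K1 = 1.6, k1 = 0.0349 h⁻¹)
    target ⇌ isomer of the product A (K2 = 0.68, k2 = 0.164 h⁻¹)
    isomer of the product A ⇌ isomer of the product B (K3 = 0.195, k3 = 0.00174 h⁻¹)
    crystals ⇌ target, rate k4*(cs4 - [target]) while solid is left; crystals form when [target] > cs4 (cs4 = 2.5 mM, k4 = 0.301 h⁻¹)

substrate 0.065 M; time 15 d

- the state of affairs at 15 d: stopped, and by what, or still going (all of the substrate has reacted / it is still moving / forward and back rates have come level)
- the target standing at 15 d, as a percentage of the substrate charged
- the isomer of the product A standing at 15 d, as a percentage of the substrate charged

Two slow clocks matter in this flask: the way back of step 3, with a half-life of 3.24 d, is longer than the 0.828 d of substrate by step 1 forward, yet the run of 15 d holds 4.63 of the first and 18.1 of the second.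

We count in fractions of the charge. Without crystals, dissolved target at rest would be 41.0%, more than the saturation share 3.85%. So in this flask crystals stay, and dissolved target ends at that share. The other forms at rest then follow from the equilibrium constants, which is thermodynamic control:

substrate at rest: 2.40%

isomer of the product A: 2.62%

isomer of the product B: 0.510%

Once dissolved target stands at that share, the substrate's excess over its rest level halves every 0.828 d: this is the excess half-life, and we count it.

The bracket on target, crystals included, has two sides. From above, we suppose no isomer of the product B has formed:

95.0%

From below, we take that isomer complete and, as a margin for the time dissolved target stands above saturation, let the substrate excess halve every 3.24 d instead: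

90.5%

The run of 15 d is longer than either clock, so we commit to the rest state, with forward and back rates level:

94.5%

The forecast said forward and back rates have come level, with 94.5% target and 2.6% isomer of the product A, on the grounds that “The slowest relaxations take roughly 30 to 110 h”.

The flask ends so: forward and back rates have come level, with 94.5% target and 2.62% isomer of the product A. Crystals in this flask stand at 90.6% of the charge at 15.0 d. The neighbour flask, same charge, read at 4.0 d, has had 4.83 half-lives, so the count gives 5.83%, and that flask reads substrate 6.78%.

Its constants belong to no real substance.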